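**Assumptions (one line):** (2S)-pinocembrin is commercially available. C-8 of its A-ring is the more nucleophilic ortho position, and any C-6 isomer is separable. The C-2′ hemiketal of the target is the thermodynamic anomer and re-equilibrates under mild acid.

**Retrosynthesis**
1. The target hemiketal comes from hydration of the cyclic dienol ether **12** as the last step, so the ring oxygen O1′ stays locked until the end.
2. **12** comes from Shiina macrolactonization of acid **11**, which closes the 10-membered aryl lactone on a rigid trans-4,6-disubstituted tetrahydropyran.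
3. Key step: **11** comes from a vinylogous (Ferrier-type) Friedel–Crafts C-8 arylation of (2S)-pinocembrin (**10**). The arene adds to the 2-styryl dihydropyranyl oxocarbenium derived from hemiketal **9**. The phloroglucinol-type ring is transiently dearomatized, and C4′ is set trans to C6′.
4. **9** comes from styryl-Li/CeCl3 addition to lactone **7**, which comes from oxidative cleavage of **6**, from RCM of **5**, from Brown allylation of hex-5-enal.
5. Rings are formed in this order: δ-lactone (RCM), dihydropyran hemiketal, aryl–C bond and THP enol ether, 10-membered lactone, final hemiketal.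

---

**Step 1**
Reactants: **1** hex-5-enal; **2** (−)-B-allyldiisopinocampheylborane (the Ipc2B-allyl antipode that delivers the (R)-carbinol).
Product: **3** (R)-nona-1,8-dien-4-ol.
Conditions: Et2O, −78 °C, 1 h; then NaOH, H2O2, 0 °C → rt.
Reagents that add atoms: **2**, adding the allyl group, `C=CCB(C1CC2CC(C1C)C2(C)C)C1CC2CC(C1C)C2(C)C`.
Why: Brown asymmetric allylboration through a chair Zimmerman–Traxler transition state sets C6′ as (R), with ≥90% ee expected.

**Step 2**
Reactants: **3**; **4** acryloyl chloride.
Product: **5** (R)-nona-1,8-dien-4-yl acrylate.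
Conditions: **4**, iPr2NEt, CH2Cl2, −20 → 0 °C.
Reagents that add atoms: acryloyl chloride, `C=CC(=O)Cl`.
Why: Simple O-acylation of the secondary alcohol; the stereocentre is untouched.

**Step 3**
Reactant: **5**.
Product: **6** (R)-6-(pent-4-en-1-yl)-5,6-dihydro-2H-pyran-2-one.
Conditions: Grubbs II (5 mol %), CH2Cl2 (5 mM), 40 °C.
Reagents that add atoms: none.
Why: Ring-closing metathesis of the acrylate with the allyl terminus forms the six-membered unsaturated lactone much faster than any reaction of the pentenyl alkene. C6′ is unchanged.

**Step 4**
Reactant: **6**.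
Product: **7** 4-[(2R)-6-oxo-3,6-dihydro-2H-pyran-2-yl]butanoic acid.
Conditions: OsO4 (2 mol %), Oxone (4 equiv), DMF, 25 °C.
Reagents that add atoms: Oxone, `OOS(=O)(=O)[O-].[K+]`, supplying the carboxyl oxygens.
Why: Borhan oxidative cleavage converts the electron-rich terminal alkene directly to CO2H. The electron-poor enoate alkene is much less reactive, and C6′ is untouched.

**Step 5**
Reactants: **7**; **8** (E)-β-bromostyrene, converted in situ to (E)-styryllithium and then the organocerium.
Product: **9** 4-[(2R)-6-hydroxy-6-[(E)-2-phenylethenyl]-3,6-dihydro-2H-pyran-2-yl]butanoic acid, a hemiketal (anomeric mixture, in equilibrium with the open Z-dienone).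
Conditions: **8**, t-BuLi (2 equiv), Et2O, −78 °C; then CeCl3, **7**, THF, −78 °C; quench with aq. NH4Cl at −78 °C.
Reagents that add atoms: styryl group from **8**, `Br/C=C/c1ccccc1`.
Why: The acid is protected in situ as its carboxylate, and the organocerium adds 1,2 to the lactone carbonyl. The stable tetrahedral intermediate gives the hemiketal on quench, so there is no over-addition. The new C-2′ centre is labile and is resolved later.

**Step 6 (key step)**
Reactants: **9**; **10** (2S)-pinocembrin (2 equiv).
Product: **11** 4-[(2R,4R)-4-[(2S)-5,7-dihydroxy-4-oxo-2-phenylchroman-8-yl]-6-[(E)-styryl]-3,4-dihydro-2H-pyran-2-yl]butanoic acid.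
Conditions: Sc(OTf)3 (10 mol %), 4 Å MS, CH2Cl2, −20 → 0 °C; quench with Et3N.
Reagents that add atoms: none (the arene is **10**).
Why: Proposed new method: acid ionizes the tertiary hemiketal **9** to a stabilized O1′=C2′–C3′=C4′ oxocarbenium. The A-ring of **10** attacks the γ-carbon C4′ through its dienol/cyclohexadienone tautomer, so the ring is transiently dearomatized. Axial attack on the half-chair, anti to the pseudo-equatorial C6′ chain, gives the 4,6-trans product (4′R with 6′R) and the conjugated 2-styryl enol ether, which locks O1′. The closest known reaction type is Ferrier-type C-arylation of glycals, extended vinylogously to a ketone-derived 2-vinyl oxocarbenium. C-8 selectivity over C-6 is assumed; the C-6 isomer and any cis epimer are removed by chromatography.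

**Step 7**
Reactant: **11**.
Product: **12** macrocyclic aryl lactone carrying the cyclic dienol ether (dehydrated target).
Conditions: MNBA (1.5 equiv), DMAP (6 equiv), CH2Cl2, syringe-pump addition to 2 mM, 25 °C.
Reagents that add atoms: none.
Why: Shiina macrolactonization esterifies only the reactive 7-OH, because the 5-OH is H-bonded to the C4 carbonyl. The trans-1,3-THP arrangement preorganizes the seco acid. Because O1′ is an enol-ether oxygen, no free C6′-OH can form a δ-lactone.

**Step 8**
Reactant: **12**.
Product: **13** target.
Conditions: PPTS (20 mol %), THF–H2O (9:1), 25 °C, 3 h.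
Reagents that add atoms: water, `O`.
Why: Protonation of the 2-oxy-diene at C3′ gives the styryl-stabilized oxocarbenium, and axial capture by water gives the anomeric hemiketal (R at C2′). C4′ and C6′ are not involved, and the flavanone C-2 (S) is not touched under these mild acidic conditions.

---

**Compound list**

| No. | Name | SMILES | Role |
|---|---|---|---|
| 1 | hex-5-enal | `C=CCCCC=O` | starting material |
| 2 | (−)-B-allyldiisopinocampheylborane (pinane stereocentres from (+)-α-pinene, not drawn) | `C=CCB(C1CC2CC(C1C)C2(C)C)C1CC2CC(C1C)C2(C)C` | starting material |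
| 3 | (R)-nona-1,8-dien-4-ol | `C=CC[C@H](O)CCCC=C` | intermediate |
| 4 | acryloyl chloride | `C=CC(=O)Cl` | starting material |
| 5 | (R)-nona-1,8-dien-4-yl acrylate | `C=CC[C@H](OC(=O)C=C)CCCC=C` | intermediate |
| 6 | (R)-6-(pent-4-en-1-yl)-5,6-dihydro-2H-pyran-2-one | `O=C1C=CC[C@@H](CCCC=C)O1` | intermediate |
| 7 | 4-[(2R)-6-oxo-3,6-dihydro-2H-pyran-2-yl]butanoic acid | `O=C1C=CC[C@@H](CCCC(=O)O)O1` | intermediate |
| 8 | (E)-β-bromostyrene | `Br/C=C/c1ccccc1` | starting material |
| 9 | hemiketal acid (C-2′ unspecified) | `OC(=O)CCC[C@@H]1CC=CC(O)(/C=C/c2ccccc2)O1` | intermediate |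
| 10 | (2S)-pinocembrin | `O=C1C[C@H](Oc2cc(O)cc(O)c12)c1ccccc1` | starting material |
| 11 | 8-(dihydropyranyl)-flavanone acid | `OC(=O)CCC[C@@H]1C[C@H](C=C(/C=C/c2ccccc2)O1)c1c(O)cc(O)c2c1O[C@H](c1ccccc1)CC2=O` | intermediate |
| 12 | macrolactone dienol ether | `O=C1CCC[C@@H]2C[C@H](C=C(/C=C/c3ccccc3)O2)c2c(cc(O)c3c2O[C@H](c2ccccc2)CC3=O)O1` | intermediate |
| 13 | CID21592353, target (C32H30O7) | `O=C1CCC[C@@H]2C[C@H](C[C@](O)(/C=C/c3ccccc3)O2)c2c(cc(O)c3c2O[C@H](c2ccccc2)CC3=O)O1` | target |

**Totals:** 8 steps in total; longest linear sequence 8 steps (hex-5-enal → 3 → 5 → 6 → 7 → 9 → 11 → 12 → 13).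

**Three steps most likely to fail**
1. **Step 6 (key Friedel–Crafts).** Risks are C-6 versus C-8 attack, attack at the styryl terminus, a cis C4′ epimer, and δ-lactonization of the open hydroxy acid.
   *Fallback:* use phloroglucinol as the nucleophile, so the symmetry removes the C-6/C-8 issue. Then macrolactonize and build the flavanone ring last by cinnamoylation and oxa-Michael cyclization.
2. **Step 7 (10-membered macrolactonization).** The ring may dimerize or strain may prevent closure.
   *Fallback:* go tether-first. Make the methyl ketal acid of **9** (HC(OMe)3/CSA, then LiOH), esterify **10** with it (DCC/DMAP), and close the ring by intramolecular ketal-ionization Friedel–Crafts at high dilution.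
3. **Step 5 (styryl addition to the lactone acid).** Over-addition, 1,4-addition, or γ-deprotonation of the enoate could intervene.
   *Fallback:* open **7** with MeNH(OMe)·HCl/AlMe3 to the hydroxy Weinreb amide and protect it as the TES ether. Add (E)-styrylMgBr, then desilylate with HF·pyridine to give **9** by in situ cyclization.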